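**Retrosynthetic overview**

1. Target 20 is a tetra-ortho-substituted benzophenone. In ring A (the 2,6-dimethoxyphenyl ring) the ketone-bearing carbon C1' lies between the two oxygen-bearing carbons C2' and C6'. The C1'–C(=O) bond and the neighbouring C2'–O bond are cut together, giving 3-methoxybenzyne 16 and the ring B benzoic acid 13 (aryne insertion into the acid C–O bond); the freed C2' phenol is then methylated.
2. Acid 13 comes from phthalide 10 by hydroxide opening and exhaustive benzylation. Phthalide 10 comes from 4-methoxy-3-methylphenol 1 by O-carbamate ortho-Fries shift, amide-directed metalation–formylation, reduction and lactonisation.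
3. Endgame: methylation of the ring A phenol, hydrogenolysis of both benzyl ethers, acetylation of the primary alcohol.
4. Ring order: ring B is bought as phenol 1 and only substituted (a lactone ring is closed in step 5 as a temporary device and opened in step 6). Ring A enters as the aryne in step 8. No ring of the target is built.

Key step: step 8

**Assumptions**

- The ring B phenol is carried through the metalation as a MOM ether, not a benzyl ether, because s-BuLi held by the neighbouring amide could also remove an ArOCH2Ph proton. The MOM group is lost during lactonisation, and both benzyl ethers are then put on together.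
- Diol 19 may equilibrate with its cyclic hemiketal (hydroxymethyl onto the ketone); acetylation should drain the open form.
- Compounds 1, 2 and 14, and the 2-bromo-3-methoxyphenol used in one fallback, are taken as commercially available.

**Route**

Step 1
Reactants: 1 4-methoxy-3-methylphenol; 2 N,N-diethylcarbamoyl chloride
Product: 3 4-methoxy-3-methylphenyl N,N-diethylcarbamate
Conditions: K2CO3, MeCN, reflux
Reagents that add atoms: none
Why: O-carbamoylation of the phenoxide by nucleophilic acyl substitution on the carbamoyl chloride is the routine way to aryl O-carbamates.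

Step 2
Reactants: 3 4-methoxy-3-methylphenyl N,N-diethylcarbamate
Product: 5 N,N-diethyl-2-hydroxy-5-methoxy-4-methylbenzamide, via ortho-lithiated carbamate 4 (not isolated)
Conditions: s-BuLi, TMEDA, THF, −78 °C to rt; aq NH4Cl
Reagents that add atoms: none
Why: Anionic ortho-Fries rearrangement, in which the O-carbamate directs lithiation to the open ortho C–H (the other ortho site is crowded by the ring methyl) and the aryllithium takes over the carbamoyl group by a 1,3-O-to-C shift on warming.

Step 3
Reactants: 5 N,N-diethyl-2-hydroxy-5-methoxy-4-methylbenzamide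
Product: 6 N,N-diethyl-5-methoxy-2-(methoxymethoxy)-4-methylbenzamide
Conditions: NaH, MOMCl, DMF, 0 °C to rt
Reagents that add atoms: chloromethyl methyl ether (MOMCl), COCCl
Why: Williamson-type O-alkylation of the sodium phenoxide gives an acetal protecting group that has no benzylic C–H for s-BuLi to attack and that falls off without a separate step in step 5.

Step 4
Reactants: 6 N,N-diethyl-5-methoxy-2-(methoxymethoxy)-4-methylbenzamide
Product: 8 N,N-diethyl-2-formyl-3-methoxy-6-(methoxymethoxy)-4-methylbenzamide, via aryllithium 7 (not isolated)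
Conditions: s-BuLi, TMEDA, THF, −78 °C; DMF, −78 °C to rt; aq NH4Cl
Reagents that add atoms: N,N-dimethylformamide, CN(C)C=O
Why: Directed ortho metalation should take place at the one C–H flanked by the tertiary amide and the methoxy group (cooperative 1,3-directors), and the aryllithium is formylated by DMF; the site beside the MOM ether has one weaker director and is crowded by the methyl group.

Step 5
Reactants: 8 N,N-diethyl-2-formyl-3-methoxy-6-(methoxymethoxy)-4-methylbenzamide
Product: 10 7-hydroxy-4-methoxy-5-methylisobenzofuran-1(3H)-one, via hydroxymethyl amide 9 (not isolated)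
Conditions: NaBH4, MeOH, 0 °C; then conc. HCl, MeOH, 60 °C
Reagents that add atoms: none
Why: Borohydride reduction gives the benzylic alcohol, which under acid displaces diethylamine from the neighbouring hindered amide (lactonisation to the phthalide), while the same acid cleaves the MOM acetal by transfer to methanol.

Step 6
Reactants: 10 7-hydroxy-4-methoxy-5-methylisobenzofuran-1(3H)-one
Product: 12 benzyl 6-(benzyloxy)-2-[(benzyloxy)methyl]-3-methoxy-4-methylbenzoate, via dipotassium hydroxy carboxylate 11 (not isolated)
Conditions: KOH, MeOH/H2O, reflux, evaporate to dryness; then powdered KOH, BnBr (excess), DMSO, rt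
Reagents that add atoms: potassium hydroxide, [K+].[OH-]; benzyl bromide, BrCc1ccccc1
Why: Lactone saponification followed by Williamson alkylation in KOH/DMSO benzylates phenoxide, primary alkoxide and carboxylate; any phthalide re-formed from a benzyl ester with a free alkoxide is re-opened by the excess hydroxide, whereas ether formation is irreversible, so the material should funnel to 12.

Step 7
Reactants: 12 benzyl 6-(benzyloxy)-2-[(benzyloxy)methyl]-3-methoxy-4-methylbenzoate
Product: 13 6-(benzyloxy)-2-[(benzyloxy)methyl]-3-methoxy-4-methylbenzoic acid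
Conditions: KOH, DMSO/H2O, 90 °C; then 1 M HCl, 0 °C
Reagents that add atoms: potassium hydroxide, [K+].[OH-]
Why: Ester saponification with poorly solvated hydroxide in wet DMSO should cleave the di-ortho-substituted benzyl ester, the two benzyl ethers are inert to base, and the acid cannot relactonise without losing benzyl alcohol.

Step 8
Reactants: 13 6-(benzyloxy)-2-[(benzyloxy)methyl]-3-methoxy-4-methylbenzoic acid; 14 3-methoxy-2-(trimethylsilyl)phenyl trifluoromethanesulfonate
Product: 17 {6-(benzyloxy)-2-[(benzyloxy)methyl]-3-methoxy-4-methylphenyl}(2-hydroxy-6-methoxyphenyl)methanone, via caesium carboxylate 15 (not isolated), via 3-methoxybenzyne 16 (not isolated)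
Conditions: Cs2CO3 (0.5 equiv), MeOH, rt, evaporate, dry (PhMe azeotrope); then 14 (1.3 equiv), CsF, THF, 125 °C, sealed tube; aq NH4Cl
Reagents that add atoms: none
Why: Fluoride attacks silicon in 14 and triflate leaves to give aryne 16, whose carbon remote from the methoxy group is attacked by the carboxylate oxygen of 15, so that the aryl anion sits on the carbon next to the methoxy group. That anion attacks the ester carbonyl held ortho to it (4-exo-trig) to give a transient four-membered alkoxide, which opens by C–O cleavage to the caesium phenoxide of 17, so the aryl–C(=O) bond and the adjacent aryl–O bond form in one operation. The closest known reaction type is the insertion of arynes into the C–O bond of carboxylic acids, aromatic acids included, to give ortho-hydroxyaryl ketones; acid 13 is a more hindered member of the same class. No ring of the product is closed (the four-membered ring is only transient) and no stereocentre is formed. The step needs regioselective addition to the unsymmetrical aryne, which the inductively withdrawing methoxy group secures by making the distal aryne carbon the electrophilic one and stabilising the anion beside it. It also needs acyl transfer to outrun protonation of the aryl anion, which the dry preformed caesium salt (no acid proton) and the high temperature favour, while the small excess of 14 limits O-arylation of the product phenoxide.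

Step 9
Reactants: 17 {6-(benzyloxy)-2-[(benzyloxy)methyl]-3-methoxy-4-methylphenyl}(2-hydroxy-6-methoxyphenyl)methanone
Product: 18 {6-(benzyloxy)-2-[(benzyloxy)methyl]-3-methoxy-4-methylphenyl}(2,6-dimethoxyphenyl)methanone
Conditions: MeI, K2CO3, DMF, 40 °C
Reagents that add atoms: iodomethane, CI
Why: Williamson O-methylation of the only free phenol (ring A) completes the 2,6-dimethoxyphenyl ring while the ring B phenol stays masked as its benzyl ether.

Step 10
Reactants: 18 {6-(benzyloxy)-2-[(benzyloxy)methyl]-3-methoxy-4-methylphenyl}(2,6-dimethoxyphenyl)methanone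
Product: 19 (2,6-dimethoxyphenyl)[6-hydroxy-2-(hydroxymethyl)-3-methoxy-4-methylphenyl]methanone
Conditions: H2 (1 atm), 10% Pd/C, EtOAc, rt, stopped after uptake of two equivalents
Reagents that add atoms: none
Why: Catalytic hydrogenolysis should cleave the two unhindered PhCH2–O bonds, while the ring B CH2–O bond and the ketone are each shielded by two ortho substituents and should survive if the reaction is stopped in time.

Step 11
Reactants: 19 (2,6-dimethoxyphenyl)[6-hydroxy-2-(hydroxymethyl)-3-methoxy-4-methylphenyl]methanone
Product: 20 [2-(2,6-dimethoxybenzoyl)-3-hydroxy-6-methoxy-5-methylphenyl]methyl acetate (preacredinone A)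
Conditions: Ac2O (1.1 equiv), pyridine, CH2Cl2, 0 °C
Reagents that add atoms: acetic anhydride, CC(=O)OC(C)=O
Why: Chemoselective O-acetylation is expected because the primary hydroxyl is far more nucleophilic than the ring B phenol, which is hydrogen-bonded to the ortho ketone and sterically flanked.

**Compound list**

1 | 4-methoxy-3-methylphenol | COc1ccc(O)cc1C | starting material
2 | N,N-diethylcarbamoyl chloride | CCN(CC)C(Cl)=O | starting material
3 | 4-methoxy-3-methylphenyl N,N-diethylcarbamate | CCN(CC)C(=O)Oc1ccc(OC)c(C)c1 | intermediate
4 | 2-lithio-4-methoxy-5-methylphenyl N,N-diethylcarbamate | [Li]c1cc(OC)c(C)cc1OC(=O)N(CC)CC | intermediate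
5 | N,N-diethyl-2-hydroxy-5-methoxy-4-methylbenzamide | CCN(CC)C(=O)c1cc(OC)c(C)cc1O | intermediate
6 | N,N-diethyl-5-methoxy-2-(methoxymethoxy)-4-methylbenzamide | CCN(CC)C(=O)c1cc(OC)c(C)cc1OCOC | intermediate
7 | N,N-diethyl-2-lithio-3-methoxy-6-(methoxymethoxy)-4-methylbenzamide | CCN(CC)C(=O)c1c([Li])c(OC)c(C)cc1OCOC | intermediate
8 | N,N-diethyl-2-formyl-3-methoxy-6-(methoxymethoxy)-4-methylbenzamide | CCN(CC)C(=O)c1c(C=O)c(OC)c(C)cc1OCOC | intermediate
9 | N,N-diethyl-2-(hydroxymethyl)-3-methoxy-6-(methoxymethoxy)-4-methylbenzamide | CCN(CC)C(=O)c1c(CO)c(OC)c(C)cc1OCOC | intermediate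
10 | 7-hydroxy-4-methoxy-5-methylisobenzofuran-1(3H)-one | O=C1OCc2c(OC)c(C)cc(O)c12 | intermediate
11 | dipotassium 2-(hydroxymethyl)-3-methoxy-4-methyl-6-oxidobenzoate | [K+].[K+].[O-]C(=O)c1c([O-])cc(C)c(OC)c1CO | intermediate
12 | benzyl 6-(benzyloxy)-2-[(benzyloxy)methyl]-3-methoxy-4-methylbenzoate | O=C(OCc1ccccc1)c1c(OCc2ccccc2)cc(C)c(OC)c1COCc1ccccc1 | intermediate
13 | 6-(benzyloxy)-2-[(benzyloxy)methyl]-3-methoxy-4-methylbenzoic acid | OC(=O)c1c(OCc2ccccc2)cc(C)c(OC)c1COCc1ccccc1 | intermediate
14 | 3-methoxy-2-(trimethylsilyl)phenyl trifluoromethanesulfonate | COc1cccc(OS(=O)(=O)C(F)(F)F)c1[Si](C)(C)C | starting material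
15 | caesium 6-(benzyloxy)-2-[(benzyloxy)methyl]-3-methoxy-4-methylbenzoate | [Cs+].[O-]C(=O)c1c(OCc2ccccc2)cc(C)c(OC)c1COCc1ccccc1 | intermediate
16 | 3-methoxybenzyne (1-methoxycyclohexa-1,3-dien-5-yne) | COC1=CC=CC#C1 | intermediate
17 | {6-(benzyloxy)-2-[(benzyloxy)methyl]-3-methoxy-4-methylphenyl}(2-hydroxy-6-methoxyphenyl)methanone | COc1cccc(O)c1C(=O)c1c(OCc2ccccc2)cc(C)c(OC)c1COCc1ccccc1 | intermediate
18 | {6-(benzyloxy)-2-[(benzyloxy)methyl]-3-methoxy-4-methylphenyl}(2,6-dimethoxyphenyl)methanone | COc1cccc(OC)c1C(=O)c1c(OCc2ccccc2)cc(C)c(OC)c1COCc1ccccc1 | intermediate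
19 | (2,6-dimethoxyphenyl)[6-hydroxy-2-(hydroxymethyl)-3-methoxy-4-methylphenyl]methanone | COc1cccc(OC)c1C(=O)c1c(O)cc(C)c(OC)c1CO | intermediate
20 | [2-(2,6-dimethoxybenzoyl)-3-hydroxy-6-methoxy-5-methylphenyl]methyl acetate (preacredinone A) | COc1cccc(OC)c1C(=O)c1c(O)cc(C)c(OC)c1COC(C)=O | target

**Step count**

Total step count: 11. Longest linear sequence: 11 steps (1 to 20); the aryne precursor 14 is bought.

**Steps most likely to fail**

Step 8. The aryl anion may be protonated, or may fail to reach the shielded carbonyl between the two ortho substituents of ring B, so that the sequence stops at the aryl ester stage. The product phenoxide may also add to further aryne. The fallback sets out from acid 13 and builds the same ortho-metalated aryl ester without an aryne. Acid 13 with oxalyl chloride and catalytic DMF in CH2Cl2 should give 6-(benzyloxy)-2-[(benzyloxy)methyl]-3-methoxy-4-methylbenzoyl chloride F1. Acylation of 2-bromo-3-methoxyphenol (COc1cccc(O)c1Br) with F1 (Et3N, DMAP, CH2Cl2) should give 2-bromo-3-methoxyphenyl 6-(benzyloxy)-2-[(benzyloxy)methyl]-3-methoxy-4-methylbenzoate F2. Bromine–lithium exchange on F2 with n-BuLi in THF at −100 °C places the anion at the carbon between the ester oxygen and the methoxy group, with no proton source and no aryne present. The known anionic 1,3-O-to-C acyl shift then leads, after aq NH4Cl, back to the route at 17.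

Step 6. The carboxylate may be benzylated before the primary alkoxide, and the resulting ester may re-close to the phthalide faster than it is re-opened, so that only the phenol ends up benzylated. The fallback sets out from aldehyde 8 and protects the alcohol while the carboxyl carbon is still an unreactive amide. NaBH4 in MeOH gives 9, now isolated at neutral pH. NaH and BnBr in THF should give N,N-diethyl-2-[(benzyloxy)methyl]-3-methoxy-6-(methoxymethoxy)-4-methylbenzamide F3. Dilute HCl in MeOH at rt removes the MOM group to give N,N-diethyl-2-[(benzyloxy)methyl]-6-hydroxy-3-methoxy-4-methylbenzamide F4. K2CO3 and BnBr in DMF give N,N-diethyl-6-(benzyloxy)-2-[(benzyloxy)methyl]-3-methoxy-4-methylbenzamide F5. Reduction of the hindered tertiary amide with Cp2Zr(H)Cl in THF should give 6-(benzyloxy)-2-[(benzyloxy)methyl]-3-methoxy-4-methylbenzaldehyde F6. Pinnick oxidation (NaClO2, NaH2PO4, 2-methyl-2-butene, t-BuOH/H2O) then comes back to the route at 13.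

Step 11. The ring B phenol may be acetylated along with, or in competition with, the primary alcohol, giving mixtures of mono- and diacetates. The fallback sets out from diol 19 and gives up selectivity in the acylation. Excess Ac2O with DMAP in pyridine should give [3-acetoxy-2-(2,6-dimethoxybenzoyl)-6-methoxy-5-methylphenyl]methyl acetate F7. Pyrrolidine (1 equiv) in MeCN at 0 °C then cleaves the much more reactive aryl acetate by aminolysis and leaves the alkyl acetate, coming back to the route at 20.

**Further compounds**

F1 | step 8 | 6-(benzyloxy)-2-[(benzyloxy)methyl]-3-methoxy-4-methylbenzoyl chloride | O=C(Cl)c1c(OCc2ccccc2)cc(C)c(OC)c1COCc1ccccc1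
F2 | step 8 | 2-bromo-3-methoxyphenyl 6-(benzyloxy)-2-[(benzyloxy)methyl]-3-methoxy-4-methylbenzoate | COc1cccc(OC(=O)c2c(OCc3ccccc3)cc(C)c(OC)c2COCc2ccccc2)c1Br
F3 | step 6 | N,N-diethyl-2-[(benzyloxy)methyl]-3-methoxy-6-(methoxymethoxy)-4-methylbenzamide | CCN(CC)C(=O)c1c(COCc2ccccc2)c(OC)c(C)cc1OCOC
F4 | step 6 | N,N-diethyl-2-[(benzyloxy)methyl]-6-hydroxy-3-methoxy-4-methylbenzamide | CCN(CC)C(=O)c1c(COCc2ccccc2)c(OC)c(C)cc1O
F5 | step 6 | N,N-diethyl-6-(benzyloxy)-2-[(benzyloxy)methyl]-3-methoxy-4-methylbenzamide | CCN(CC)C(=O)c1c(COCc2ccccc2)c(OC)c(C)cc1OCc1ccccc1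
F6 | step 6 | 6-(benzyloxy)-2-[(benzyloxy)methyl]-3-methoxy-4-methylbenzaldehyde | O=Cc1c(OCc2ccccc2)cc(C)c(OC)c1COCc1ccccc1
F7 | step 11 | [3-acetoxy-2-(2,6-dimethoxybenzoyl)-6-methoxy-5-methylphenyl]methyl acetate | COc1cccc(OC)c1C(=O)c1c(OC(C)=O)cc(C)c(OC)c1COC(C)=O
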